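## Retrosynthetic overview

1. Enone C=C: Claisen–Schmidt disconnection into a ring A catechol methyl ketone and a ring B benzaldehyde; the E geometry is set in this last step.
2. Ring B O–CH3 (key C–O bond): site-selective methylation of the hydrogen-bonded 2-OH of a 2,4-dihydroxy-3-prenylbenzaldehyde, with the 4-OH left free and no protecting group.
3. Ring B C3–prenyl bond: traced back through a [3,3] shift to an aryl O–C(CH3)2CH=CH2 ether, i.e. a second C–O bond made by O-allylation of the 4-OH of the resorcinol aldehyde.
4. The tertiary allyl donor is a mixed tert-butyl carbonate of the tertiary allylic alcohol.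
5. Ring formation: none; rings A and B are both bought as intact benzene rings.

Assumption: the target has no stereocentre, so "single enantiomer" is read as the single (E)-alkene isomer drawn, which is the only stereochemical element to control.

## Route

Step 1
Reactants: 1 2-methylbut-3-en-2-ol
Product: 3 tert-butyl (2-methylbut-3-en-2-yl) carbonate, via lithium alkoxide 2 (not isolated)
Conditions: n-BuLi (1.05 equiv), THF, 0 °C, 30 min; then Boc2O (1.1 equiv), 0 °C to rt, 3 h; H2O quench, distil
Reagents that add atoms: di-tert-butyl dicarbonate (Boc2O), CC(C)(C)OC(=O)OC(=O)OC(C)(C)C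
Why: Alkoxycarbonylation of a pre-formed tertiary lithium alkoxide with Boc2O is the standard way to this allyl donor, the alkoxide being used because the hindered tertiary alcohol itself acylates poorly.

Step 2
Reactants: 4 2,4-dihydroxybenzaldehyde; 3 tert-butyl (2-methylbut-3-en-2-yl) carbonate (1.3 equiv)
Product: 5 2-hydroxy-4-[(2-methylbut-3-en-2-yl)oxy]benzaldehyde
Conditions: Pd(PPh3)4 (3 mol%), 4 Å MS, THF, 0 °C, 3 h, Ar; filter through silica to remove palladium
Reagents that add atoms: none
Why: Tsuji–Trost O-allylation: zerovalent palladium ionises 3 to a 1,1-dimethylallyl palladium cation and tert-butoxide (after loss of CO2), the base deprotonates only the more acidic, non-hydrogen-bonded 4-OH, and the phenoxide attacks the more substituted allyl terminus under kinetic control at 0 °C, so the tertiary ether forms and the chelated 2-OH stays free.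

Step 3
Reactants: 5 2-hydroxy-4-[(2-methylbut-3-en-2-yl)oxy]benzaldehyde
Product: 7 2,4-dihydroxy-3-(3-methylbut-2-en-1-yl)benzaldehyde, via ortho-dienone 6 (not isolated)
Conditions: PhNEt2, 130 °C, 2 h, Ar; cold 1 M HCl wash
Reagents that add atoms: none
Why: Aromatic Claisen rearrangement ([3,3]-sigmatropic shift, then enolisation of 6): the tertiary allyl aryl ether rearranges at modest temperature with allyl transposition, so the linear 3-methylbut-2-enyl group arrives on carbon, and the 2-OH···O=CH hydrogen bond fixes C3–C4 as the enol-ether double bond so that migration goes to C3 and not C5; the basic solvent suppresses acid-induced chroman closure.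

Step 4
Reactants: 7 2,4-dihydroxy-3-(3-methylbut-2-en-1-yl)benzaldehyde
Product: 8 4-hydroxy-2-methoxy-3-(3-methylbut-2-en-1-yl)benzaldehyde
Conditions: Cu(OAc)2 (20 mol%), 4,4'-di-tert-butyl-2,2'-bipyridine (20 mol%), MeB(OH)2 (2.5 equiv), O2 (1 atm), 4 Å MS, 1,2-dichloroethane, 45 °C, no amine base; aq. NH4Cl work-up
Reagents that add atoms: methylboronic acid, CB(O)O
Why: Proposed new method: chelate-directed oxidative O-methylation — divalent copper capped by the bipyridine binds the salicylaldehyde unit of 7 as a six-membered O,O-chelate, which acidifies the 2-OH enough for acetate to deprotonate it while the non-chelated 4-OH (no amine base present) stays protonated and off the metal; methyl transfer from boron to copper, oxidation to a trivalent copper methyl aryloxide and C–O reductive elimination then place the methyl group only on the copper-bound 2-oxygen, the weakly binding product dissociates and O2 returns monovalent copper to the divalent state; the closest known reaction type is the Chan–Lam oxidative O-methylation of phenols with methylboronic acid, which has not been used to override the normal preference for the free 4-OH of a 2,4-dihydroxybenzaldehyde.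

Step 5
Reactants: 8 4-hydroxy-2-methoxy-3-(3-methylbut-2-en-1-yl)benzaldehyde; 9 1-(3,4-dihydroxyphenyl)ethan-1-one (1.2 equiv)
Product: 11 (E)-1-(3,4-dihydroxyphenyl)-3-[4-hydroxy-2-methoxy-3-(3-methylbut-2-en-1-yl)phenyl]prop-2-en-1-one (licoagrochalcone C), via racemic aldol adduct 10 (not isolated)
Conditions: KOH (60% aq., 20 equiv), EtOH, degassed, Ar, rt to 40 °C, 48–72 h; then 2 M HCl, 0 °C, to pH 4
Reagents that add atoms: none
Why: Claisen–Schmidt condensation (crossed aldol, then E1cB loss of water from 10): only ketone 9 can enolise and only aldehyde 8 can accept, concentrated KOH compensates for the deactivation by the phenoxides, argon protects the catechol, and the conjugated enone forms under thermodynamic control as the E isomer (the transient carbinol centre of 10 is lost, so 11 has no stereocentre).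

## Compound list

1 | 2-methylbut-3-en-2-ol | CC(C)(O)C=C | starting material
2 | lithium 2-methylbut-3-en-2-olate | [Li+].[O-]C(C)(C)C=C | intermediate (not isolated)
3 | tert-butyl (2-methylbut-3-en-2-yl) carbonate | CC(C)(C)OC(=O)OC(C)(C)C=C | intermediate
4 | 2,4-dihydroxybenzaldehyde | O=Cc1ccc(O)cc1O | starting material
5 | 2-hydroxy-4-[(2-methylbut-3-en-2-yl)oxy]benzaldehyde | O=Cc1ccc(OC(C)(C)C=C)cc1O | intermediate
6 | 2-hydroxy-3-(3-methylbut-2-en-1-yl)-4-oxocyclohexa-1,5-diene-1-carbaldehyde (racemic ortho-dienone) | O=CC1=C(O)C(CC=C(C)C)C(=O)C=C1 | intermediate (not isolated)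
7 | 2,4-dihydroxy-3-(3-methylbut-2-en-1-yl)benzaldehyde | O=Cc1ccc(O)c(CC=C(C)C)c1O | intermediate
8 | 4-hydroxy-2-methoxy-3-(3-methylbut-2-en-1-yl)benzaldehyde | COc1c(C=O)ccc(O)c1CC=C(C)C | intermediate
9 | 1-(3,4-dihydroxyphenyl)ethan-1-one (3,4-dihydroxyacetophenone) | CC(=O)c1ccc(O)c(O)c1 | starting material
10 | 1-(3,4-dihydroxyphenyl)-3-hydroxy-3-[4-hydroxy-2-methoxy-3-(3-methylbut-2-en-1-yl)phenyl]propan-1-one (racemic aldol adduct) | COc1c(C(O)CC(=O)c2ccc(O)c(O)c2)ccc(O)c1CC=C(C)C | intermediate (not isolated)
11 | (E)-1-(3,4-dihydroxyphenyl)-3-[4-hydroxy-2-methoxy-3-(3-methylbut-2-en-1-yl)phenyl]prop-2-en-1-one (licoagrochalcone C) | COc1c(/C=C/C(=O)c2ccc(O)c(O)c2)ccc(O)c1CC=C(C)C | target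

## Step count and risks

Total steps: 5. Longest linear sequence: 5 steps (1 → 3 → 5 → 7 → 8 → 11), or 4 steps counted from the aromatic starting material 4.

**Step 4 (the proposed new reaction).** The risks are methylation at the free 4-OH, double methylation, or copper being tied up as an unreactive bis-chelate. The wrong isomer is easy to spot because it keeps the chelated OH signal near 11–12 ppm in the 1H NMR spectrum. The fallback uses known protecting-group chemistry, sets out from 7 and comes back to the route at 8. Compound 7 is alkylated with chloromethyl methyl ether and K2CO3 in acetone at rt, which goes to the non-chelated 4-OH and gives 2-hydroxy-4-(methoxymethoxy)-3-(3-methylbut-2-en-1-yl)benzaldehyde F1. The remaining chelated 2-OH is then methylated with iodomethane and K2CO3 in DMF at 40 °C to give 2-methoxy-4-(methoxymethoxy)-3-(3-methylbut-2-en-1-yl)benzaldehyde F2. Brief treatment with dilute HCl in methanol at rt removes the acetal and gives 8.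

**Step 5 (unprotected Claisen–Schmidt).** Both partners carry a para-phenoxide under the reaction conditions, so enolisation and addition are slow, and the catechol can oxidise if air gets in. The fallback masks the catechol; it sets out from 9 and comes back to the route at 11. Ketone 9 is treated with chloromethyl methyl ether and i-Pr2NEt in CH2Cl2 to give 1-[3,4-bis(methoxymethoxy)phenyl]ethan-1-one F3. F3 is condensed with 8 in KOH/EtOH–H2O at rt to give (E)-1-[3,4-bis(methoxymethoxy)phenyl]-3-[4-hydroxy-2-methoxy-3-(3-methylbut-2-en-1-yl)phenyl]prop-2-en-1-one F4. Dilute HCl in methanol at rt then frees the catechol and gives 11.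

**Step 3 (Claisen rearrangement).** The risks are some migration to C5, thermal loss of isoprene back to 4, and chroman closure of the product. The fallback drops the O-allylation/rearrangement sequence; it sets out from 4 and comes back to the route at 7. Compound 4 is C-prenylated directly with 1-bromo-3-methylbut-2-ene in aqueous KOH at 0 °C to rt. The ambident phenoxide is alkylated at C3, the carbon between the two oxygens, and 7 is separated by chromatography from the C5 isomer and O-alkylated material. The yield is modest, but it is a single operation and makes no compound outside the list (entry F0).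

## Further compounds

F1 | step 4 | 2-hydroxy-4-(methoxymethoxy)-3-(3-methylbut-2-en-1-yl)benzaldehyde | COCOc1ccc(C=O)c(O)c1CC=C(C)C
F2 | step 4 | 2-methoxy-4-(methoxymethoxy)-3-(3-methylbut-2-en-1-yl)benzaldehyde | COCOc1ccc(C=O)c(OC)c1CC=C(C)C
F3 | step 5 | 1-[3,4-bis(methoxymethoxy)phenyl]ethan-1-one | CC(=O)c1ccc(OCOC)c(OCOC)c1
F4 | step 5 | (E)-1-[3,4-bis(methoxymethoxy)phenyl]-3-[4-hydroxy-2-methoxy-3-(3-methylbut-2-en-1-yl)phenyl]prop-2-en-1-one | COCOc1ccc(C(=O)/C=C/c2ccc(O)c(CC=C(C)C)c2OC)cc1OCOC
F0 | step 3 | none | none
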